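**Retrosynthetic overview**

1. The C40 nonaene is cut at its two C(sp2)–C(sp2) single bonds C12–C13 and C12′–C13′, giving two C16 ring–trienyl pieces and one C8 triene linchpin (C13 to C13′, with both methyl groups).
2. Enabling feature: the chain C7–C7′ is C2-symmetric about C15=C15′, C13 and C13′ are methyl-bearing sp2 carbons, C12 and C12′ are unhindered (E)-CH termini, and the two cyclohexanone rings (C1–C6 and C1′–C6′) differ only at C5 versus C5′. The linchpin can therefore carry iodide at C13 and a pinacolboronate at C13′, the 5S,6S ring piece a stannane at C12 and the 5R,6S ring piece an iodide at C12′.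
3. Key step: in one flask, a Stille coupling (C12–C13) and then a fluoride-promoted Suzuki–Miyaura coupling (C12′–C13′) unite C16 + C8 + C16, with all nine E double bonds preformed and both tertiary aldols unprotected.
4. No ring is formed in the route: both six-membered rings are the ring of (S)-α-ionone (C6 bought). C3 is oxidised, and C5 is set in each series by the relay C3–OH (both Luche epimers are used, one per end) → hydroxyl-directed epoxidation → hydride opening.
5. The C8 linchpin is grown in two directions from (E)-1,2-dichloroethene (double Sonogashira), desymmetrised by mono-hydroboration and finished by hydrozirconation–iodination.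

Key step: step 16

Remark: (S)-(−)-α-ionone (compound 7) is taken to be purchasable as the single enantiomer; it is the only source of chirality in the route.

**Route**

Step 1
Reactants: 1 (E)-1,2-dichloroethene; 2 propyne
Product: 3 (4E)-oct-4-ene-2,6-diyne
Conditions: 2 (2.5 equiv), PdCl2(PhCN)2 (5 mol %), CuI (10 mol %), piperidine, THF, 0 → 25 °C
Reagents that add atoms: none
Why: Two-fold Sonogashira coupling on both C–Cl bonds of the symmetric dihaloethene should proceed with retention of the E geometry, the first alkynylation activating the remaining chloride so that the reaction runs through to the enediyne.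

Step 2
Reactants: 3 (4E)-oct-4-ene-2,6-diyne
Product: 4 4,4,5,5-tetramethyl-2-[(2Z,4E)-octa-2,4-dien-6-yn-2-yl]-1,3,2-dioxaborolane
Conditions: pinacolborane (1 equiv), 3 (3 equiv, excess recovered), Cp2Zr(H)Cl (5 mol %), CH2Cl2, 25 °C
Reagents that add atoms: pinacolborane, [H]B1OC(C)(C)C(C)(C)O1
Why: Zirconium-catalysed hydroboration adds Zr–H syn across one alkyne with the metal at the less hindered, methyl-bearing carbon, and Zr/B exchange should give the alkenylboronate with boron trans to the diene chain, the excess of symmetric 3 holding the reaction at mono-addition.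

Step 3
Reactants: 4 mono-boronate
Product: 6 4,4,5,5-tetramethyl-2-[(2Z,4E,6E)-7-iodoocta-2,4,6-trien-2-yl]-1,3,2-dioxaborolane, via alkenylzirconocene chloride 5 (not isolated)
Conditions: Cp2Zr(H)Cl (1.3 equiv), THF, 25 °C, dark; then I2, 0 °C
Reagents that add atoms: iodine, [I][I]
Why: Hydrozirconation of the remaining 2-alkyne (syn addition, zirconium at the methyl-bearing carbon) followed by iodinolysis of the C–Zr bond with retention should give the (E)-2-iodoalkene terminus, the alkenyl pinacolboronate being inert to both reagents.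

Step 4
Reactants: 7 (S)-α-ionone
Product: 8 ethyl (2E,4E)-3-methyl-5-[(1S)-2,6,6-trimethylcyclohex-2-en-1-yl]penta-2,4-dienoate
Conditions: (EtO)2P(O)CH2CO2Et, NaH, THF, 0 → 40 °C; chromatography to remove the minor 2Z isomer
Reagents that add atoms: triethyl phosphonoacetate, CCOC(=O)CP(=O)(OCC)OCC
Why: Horner–Wadsworth–Emmons olefination of the methyl ketone should favour the 2E dienoate, and the C6 stereocentre is expected to survive because the hindered γ-hydrogen is not removed under these conditions.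

Step 5
Reactants: 8 dienoate
Product: 9 ethyl (2E,4E)-3-methyl-5-[(1S)-2,6,6-trimethyl-4-oxocyclohex-2-en-1-yl]penta-2,4-dienoate
Conditions: tBuOOH (70 % aq.), Rh2(cap)4 (cap = caprolactamate, 1 mol %), 1,2-dichloroethane, 40 °C
Reagents that add atoms: tert-butyl hydroperoxide, CC(C)(C)OO
Why: Metal-catalysed allylic C–H oxidation with tBuOOH (hydrogen abstraction by the tert-butylperoxyl radical at the secondary allylic C3, a reaction type established for α-ionone-type cyclohexenes) should give the ring enone without base, so that the now acidic C6–H is not epimerised.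

Step 6
Reactants: 9 keto ester
Product: 10 ethyl (2E,4E)-5-[(1S,4S)-4-hydroxy-2,6,6-trimethylcyclohex-2-en-1-yl]-3-methylpenta-2,4-dienoate (OH trans to the side chain) and 11 ethyl (2E,4E)-5-[(1S,4R)-4-hydroxy-2,6,6-trimethylcyclohex-2-en-1-yl]-3-methylpenta-2,4-dienoate (OH cis to the side chain)
Conditions: NaBH4, CeCl3·7H2O, MeOH, −78 °C; chromatography to separate 10 and 11
Reagents that add atoms: none
Why: Luche 1,2-reduction of the ring enone leaves the ester untouched, and since the remote C6 substituent should discriminate the two faces of C3 only weakly, both carbinol epimers are expected and both are wanted, one for each end of the target.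

Step 7
Reactants: 10 trans allylic alcohol
Product: 12 ethyl (2E,4E)-5-[(1S,2R,3S,4S)-2,3-epoxy-4-hydroxy-2,6,6-trimethylcyclohexyl]-3-methylpenta-2,4-dienoate (epoxide and hydroxyl on the face opposite to the side chain)
Conditions: tBuOOH, VO(acac)2 (5 mol %), CH2Cl2, 0 → 25 °C
Reagents that add atoms: tert-butyl hydroperoxide, CC(C)(C)OO
Why: Vanadium-catalysed hydroxyl-directed epoxidation delivers oxygen to the face of C4=C5 that carries the C3 hydroxyl, which sets C5 with oxygen trans to the side chain, and it leaves the electron-poor dienoate alone.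

Step 8
Reactants: 12 trans epoxy alcohol
Product: 13 (2E,4E)-5-[(1S,2S,4S)-2,4-dihydroxy-2,6,6-trimethylcyclohexyl]-3-methylpenta-2,4-dien-1-ol
Conditions: LiAlH4, THF, 0 → 40 °C
Reagents that add atoms: none
Why: LiAlH4 reduces the dienoate to the allylic alcohol and should open the trisubstituted epoxide by SN2 attack of hydride at the secondary carbon C4 anti to oxygen (trans-diaxial opening), so the C5–O bond and the C5 configuration from step 7 are kept as the tertiary alcohol.

Step 9
Reactants: 13 trans triol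
Product: 14 (2E,4E)-5-[(1S,2S)-2-hydroxy-2,6,6-trimethyl-4-oxocyclohexyl]-3-methylpenta-2,4-dienal
Conditions: Dess–Martin periodinane, pyridine, CH2Cl2, 0 → 25 °C
Reagents that add atoms: none
Why: Dess–Martin oxidation converts the primary allylic alcohol and the secondary C3 alcohol into dienal and ketone in one operation, the tertiary C5 alcohol cannot be oxidised, and the auxiliary C3 stereocentre is erased on purpose.

Step 10
Reactants: 14 trans keto aldehyde
Product: 15 (3S,4S)-3-hydroxy-4-[(1E,3E,5E)-6-iodo-3-methylhexa-1,3,5-trien-1-yl]-3,5,5-trimethylcyclohexan-1-one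
Conditions: CHI3, CrCl2, dioxane/THF 6:1, 25 °C, dark
Reagents that add atoms: iodoform, IC(I)I
Why: Takai olefination: the geminal dichromium species from iodoform and CrCl2 adds only to the aldehyde (ketone and free tertiary alcohol tolerated) and elimination should give the (E)-alkenyl iodide.

Step 11
Reactants: 15 trans trienyl iodide
Product: 16 (3S,4S)-3-hydroxy-3,5,5-trimethyl-4-[(1E,3E,5E)-3-methyl-6-(trimethylstannyl)hexa-1,3,5-trien-1-yl]cyclohexan-1-one
Conditions: (Me3Sn)2 (2 equiv), PdCl2(MeCN)2 (5 mol %), NMP, 25 °C, dark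
Reagents that add atoms: hexamethylditin, C[Sn](C)(C)[Sn](C)(C)C
Why: Palladium-catalysed stannylation of the alkenyl iodide with the ditin (oxidative addition, Sn–Sn transmetalation, reductive elimination) should proceed with retention of the E geometry under neutral conditions that do not disturb the aldol.

Step 12
Reactants: 11 cis allylic alcohol
Product: 17 ethyl (2E,4E)-5-[(1S,2S,3R,4R)-2,3-epoxy-4-hydroxy-2,6,6-trimethylcyclohexyl]-3-methylpenta-2,4-dienoate (epoxide and hydroxyl on the same face as the side chain)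
Conditions: tBuOOH, VO(acac)2 (5 mol %), CH2Cl2, 0 → 25 °C
Reagents that add atoms: tert-butyl hydroperoxide, CC(C)(C)OO
Why: The same hydroxyl-directed epoxidation, now steered by the cis C3 hydroxyl, should override the steric bias of the neighbouring side chain and set C5 with oxygen cis to the side chain.

Step 13
Reactants: 17 cis epoxy alcohol
Product: 18 (2E,4E)-5-[(1S,2R,4R)-2,4-dihydroxy-2,6,6-trimethylcyclohexyl]-3-methylpenta-2,4-dien-1-ol
Conditions: LiAlH4, THF, 0 → 40 °C
Reagents that add atoms: none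
Why: As in step 8, ester reduction and SN2 hydride opening of the epoxide at the secondary C4 should leave the tertiary C5 alcohol with the configuration set in step 12.

Step 14
Reactants: 18 cis triol
Product: 19 (2E,4E)-5-[(1S,2R)-2-hydroxy-2,6,6-trimethyl-4-oxocyclohexyl]-3-methylpenta-2,4-dienal
Conditions: Dess–Martin periodinane, pyridine, CH2Cl2, 0 → 25 °C
Reagents that add atoms: none
Why: As in step 9, double Dess–Martin oxidation gives dienal and C3 ketone and spares the tertiary alcohol.

Step 15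
Reactants: 19 cis keto aldehyde
Product: 20 (3R,4S)-3-hydroxy-4-[(1E,3E,5E)-6-iodo-3-methylhexa-1,3,5-trien-1-yl]-3,5,5-trimethylcyclohexan-1-one
Conditions: CHI3, CrCl2, dioxane/THF 6:1, 25 °C, dark
Reagents that add atoms: iodoform, IC(I)I
Why: As in step 10, aldehyde-selective Takai olefination should give the (E)-alkenyl iodide.

Step 16
Reactants: 16 trans trienylstannane; 6 iodo-boronate linchpin; 20 cis trienyl iodide
Product: 22 (5S,6S,5′R,6′S)-5,5′-dihydroxy-5,6,5′,6′-tetrahydro-β,β-carotene-3,3′-dione (all-E), via C24 hexaenyl pinacolboronate 21 (not isolated)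
Conditions: (a) 16 and 6 (1:1), Pd2(dba)3 (2.5 mol %), AsPh3 (20 mol %), DMF/THF, 25 °C, dark; (b) 20 (1 equiv), CsF, H2O, second charge of Pd2(dba)3/AsPh3, same flask, 25 → 40 °C
Reagents that add atoms: none
Why: In stage (a) zerovalent palladium inserts into the C13–I bond of 6, the (E)-alkenyl group of 16 is transferred from tin, and reductive elimination forms C12–C13 to give 21, whose pinacolboronate is inert without an activator. In stage (b) fluoride turns the C13′ boronate of 21 into a fluoroborate that transmetalates to the alkenylpalladium iodide formed from 20, and reductive elimination forms C12′–C13′ and completes the nonaene. The closest known reaction type is the chemoselective Stille coupling in the presence of an alkenyl pinacolboronate followed in the same flask by Suzuki–Miyaura coupling, as practised with stannyl/boryl and halo/boryl olefin linchpins in polyene synthesis. No ring is closed and no stereocentre is created; both couplings are stereoretentive at sp2 carbon, so all nine double bonds should keep their E geometry. The selectivity needed is the hetero-pairing of the two C5-epimeric ends, and it is secured by polarity: the 5S,6S piece is a stannane that can only meet the iodide terminus and the 5R,6S piece is an iodide that can only meet the boron terminus, so neither the 5S,5′S nor the 5R,5′R isomer can form. Stage (a) is neutral and stage (b) uses fluoride in place of hydroxide, so that the tertiary aldols at C5 and C5′ should escape retro-aldol epimerisation and dehydration.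

**Compound list**

1 | (E)-1,2-dichloroethene | Cl/C=C/Cl | starting material
2 | propyne | CC#C | starting material
3 | (4E)-oct-4-ene-2,6-diyne | CC#C/C=C/C#CC | intermediate
4 | 4,4,5,5-tetramethyl-2-[(2Z,4E)-octa-2,4-dien-6-yn-2-yl]-1,3,2-dioxaborolane | C/C(B1OC(C)(C)C(C)(C)O1)=C\C=C\C#CC | intermediate
5 | alkenylzirconocene chloride from 4 (Cp2ZrCl at C7, syn to H at C6) | C/C(B1OC(C)(C)C(C)(C)O1)=C\C=C\C=C(/C)[Zr](Cl)(C1C=CC=C1)C1C=CC=C1 | intermediate (not isolated)
6 | 4,4,5,5-tetramethyl-2-[(2Z,4E,6E)-7-iodoocta-2,4,6-trien-2-yl]-1,3,2-dioxaborolane | C/C(B1OC(C)(C)C(C)(C)O1)=C\C=C\C=C(/C)I | intermediate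
7 | (S)-α-ionone | CC(=O)/C=C/[C@H]1C(C)(C)CCC=C1C | starting material
8 | ethyl (2E,4E)-3-methyl-5-[(1S)-2,6,6-trimethylcyclohex-2-en-1-yl]penta-2,4-dienoate | CCOC(=O)/C=C(C)/C=C/[C@H]1C(C)(C)CCC=C1C | intermediate
9 | ethyl (2E,4E)-3-methyl-5-[(1S)-2,6,6-trimethyl-4-oxocyclohex-2-en-1-yl]penta-2,4-dienoate | CCOC(=O)/C=C(C)/C=C/[C@H]1C(C)(C)CC(=O)C=C1C | intermediate
10 | ethyl (2E,4E)-5-[(1S,4S)-4-hydroxy-2,6,6-trimethylcyclohex-2-en-1-yl]-3-methylpenta-2,4-dienoate | CCOC(=O)/C=C(C)/C=C/[C@H]1C(C)(C)C[C@H](O)C=C1C | intermediate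
11 | ethyl (2E,4E)-5-[(1S,4R)-4-hydroxy-2,6,6-trimethylcyclohex-2-en-1-yl]-3-methylpenta-2,4-dienoate | CCOC(=O)/C=C(C)/C=C/[C@H]1C(C)(C)C[C@@H](O)C=C1C | intermediate
12 | ethyl (2E,4E)-5-[(1S,2R,3S,4S)-2,3-epoxy-4-hydroxy-2,6,6-trimethylcyclohexyl]-3-methylpenta-2,4-dienoate | CCOC(=O)/C=C(C)/C=C/[C@H]1C(C)(C)C[C@H](O)[C@@H]2O[C@]12C | intermediate
13 | (2E,4E)-5-[(1S,2S,4S)-2,4-dihydroxy-2,6,6-trimethylcyclohexyl]-3-methylpenta-2,4-dien-1-ol | OC/C=C(C)/C=C/[C@H]1C(C)(C)C[C@H](O)C[C@]1(C)O | intermediate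
14 | (2E,4E)-5-[(1S,2S)-2-hydroxy-2,6,6-trimethyl-4-oxocyclohexyl]-3-methylpenta-2,4-dienal | O=C/C=C(C)/C=C/[C@H]1C(C)(C)CC(=O)C[C@]1(C)O | intermediate
15 | (3S,4S)-3-hydroxy-4-[(1E,3E,5E)-6-iodo-3-methylhexa-1,3,5-trien-1-yl]-3,5,5-trimethylcyclohexan-1-one | I/C=C/C=C(C)/C=C/[C@H]1C(C)(C)CC(=O)C[C@]1(C)O | intermediate
16 | (3S,4S)-3-hydroxy-3,5,5-trimethyl-4-[(1E,3E,5E)-3-methyl-6-(trimethylstannyl)hexa-1,3,5-trien-1-yl]cyclohexan-1-one | C[Sn](C)(C)/C=C/C=C(C)/C=C/[C@H]1C(C)(C)CC(=O)C[C@]1(C)O | intermediate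
17 | ethyl (2E,4E)-5-[(1S,2S,3R,4R)-2,3-epoxy-4-hydroxy-2,6,6-trimethylcyclohexyl]-3-methylpenta-2,4-dienoate | CCOC(=O)/C=C(C)/C=C/[C@H]1C(C)(C)C[C@@H](O)[C@H]2O[C@@]12C | intermediate
18 | (2E,4E)-5-[(1S,2R,4R)-2,4-dihydroxy-2,6,6-trimethylcyclohexyl]-3-methylpenta-2,4-dien-1-ol | OC/C=C(C)/C=C/[C@H]1C(C)(C)C[C@@H](O)C[C@@]1(C)O | intermediate
19 | (2E,4E)-5-[(1S,2R)-2-hydroxy-2,6,6-trimethyl-4-oxocyclohexyl]-3-methylpenta-2,4-dienal | O=C/C=C(C)/C=C/[C@H]1C(C)(C)CC(=O)C[C@@]1(C)O | intermediate
20 | (3R,4S)-3-hydroxy-4-[(1E,3E,5E)-6-iodo-3-methylhexa-1,3,5-trien-1-yl]-3,5,5-trimethylcyclohexan-1-one | I/C=C/C=C(C)/C=C/[C@H]1C(C)(C)CC(=O)C[C@@]1(C)O | intermediate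
21 | (3S,4S)-3-hydroxy-3,5,5-trimethyl-4-[(1E,3E,5E,7E,9E,11Z)-3,7-dimethyl-12-(4,4,5,5-tetramethyl-1,3,2-dioxaborolan-2-yl)trideca-1,3,5,7,9,11-hexaen-1-yl]cyclohexan-1-one | C/C(B1OC(C)(C)C(C)(C)O1)=C\C=C\C=C(C)\C=C\C=C(C)\C=C\[C@H]1C(C)(C)CC(=O)C[C@]1(C)O | intermediate (not isolated)
22 | (5S,6S,5′R,6′S)-5,5′-dihydroxy-5,6,5′,6′-tetrahydro-β,β-carotene-3,3′-dione | CC(/C=C/C=C(C)/C=C/[C@H]1C(C)(C)CC(=O)C[C@]1(C)O)=C\C=C\C=C(C)\C=C\C=C(C)\C=C\[C@H]1C(C)(C)CC(=O)C[C@@]1(C)O | target

**Step count**

Total steps: 16. Longest linear sequence: 9 (steps 4, 5, 6, 7, 8, 9, 10, 11, 16).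

**Steps most likely to fail**

Step 16. What may go wrong: fluoride-induced retro-aldol/aldol epimerisation or dehydration at C5 or C5′ during the second stage, protodeboronation of the hexaenyl boronate before it couples, or incomplete consumption of 6 in the first stage. Fallback, setting out from 3 and returning at 22: double hydrozirconation–iodination of 3 (Cp2Zr(H)Cl, then I2) would give (2E,4E,6E)-2,7-diiodoocta-2,4,6-triene F1. Stille coupling of 16 with a threefold excess of F1 (Pd2(dba)3, AsPh3, DMF, 25 °C) would give the isolated C24 alkenyl iodide (3S,4S)-3-hydroxy-4-[(1E,3E,5E,7E,9E,11E)-12-iodo-3,7-dimethyltrideca-1,3,5,7,9,11-hexaen-1-yl]-3,5,5-trimethylcyclohexan-1-one F2. Iodide 20 would be converted under the conditions of step 11 into (3R,4S)-3-hydroxy-3,5,5-trimethyl-4-[(1E,3E,5E)-3-methyl-6-(trimethylstannyl)hexa-1,3,5-trien-1-yl]cyclohexan-1-one F3. A second Stille coupling of F2 with F3 then forms C12′–C13′ and gives 22 with neither base nor fluoride present.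

Step 5. What may go wrong: competing hydrogen abstraction at the doubly allylic C6–H (loss of material, erosion of enantiopurity) and oxidative attack on the dienoate chain. Fallback, setting out from 7 and returning at 9: the allylic oxidation would be run on 7 itself, the parent ketone for which it is established, to give (S)-3-oxo-α-ionone F4. The Reformatsky reagent from ethyl bromoacetate and zinc would add to the unhindered methyl ketone under non-basic conditions to give ethyl (4E)-3-hydroxy-3-methyl-5-[(1S)-2,6,6-trimethyl-4-oxocyclohex-2-en-1-yl]pent-4-enoate F5 (both carbinol epimers). Dehydration (Burgess reagent) and separation of the 2E isomer would rejoin the route at 9.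

Step 8 (the same operation recurs as step 13). What may go wrong: hydride delivery to the wrong epoxide carbon, or conjugate reduction of the dienoate. Fallback, setting out from 12 and returning at 14: Dess–Martin oxidation of 12 would give ethyl (2E,4E)-5-[(1S,2R,3R)-2,3-epoxy-2,6,6-trimethyl-4-oxocyclohexyl]-3-methylpenta-2,4-dienoate F6. SmI2 (THF/MeOH, −90 °C) cleaves only the Cα–O bond and would give ethyl (2E,4E)-5-[(1S,2S)-2-hydroxy-2,6,6-trimethyl-4-oxocyclohexyl]-3-methylpenta-2,4-dienoate F7. Reduction of ester and ketone with iBu2AlH would give 13 together with its C3 epimer (2E,4E)-5-[(1S,2S,4R)-2,4-dihydroxy-2,6,6-trimethylcyclohexyl]-3-methylpenta-2,4-dien-1-ol F8, and the oxidation of step 9 converts both into 14. The mirror detour sets out from 17 and returns at 19, through ethyl (2E,4E)-5-[(1S,2S,3S)-2,3-epoxy-2,6,6-trimethyl-4-oxocyclohexyl]-3-methylpenta-2,4-dienoate F9, ethyl (2E,4E)-5-[(1S,2R)-2-hydroxy-2,6,6-trimethyl-4-oxocyclohexyl]-3-methylpenta-2,4-dienoate F10, and 18 together with its C3 epimer (2E,4E)-5-[(1S,2R,4S)-2,4-dihydroxy-2,6,6-trimethylcyclohexyl]-3-methylpenta-2,4-dien-1-ol F11.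

**Further compounds**

F1 | step 16 | (2E,4E,6E)-2,7-diiodoocta-2,4,6-triene | C/C(I)=C\C=C\C=C(/C)I
F2 | step 16 | (3S,4S)-3-hydroxy-4-[(1E,3E,5E,7E,9E,11E)-12-iodo-3,7-dimethyltrideca-1,3,5,7,9,11-hexaen-1-yl]-3,5,5-trimethylcyclohexan-1-one | C/C(I)=C\C=C\C=C(C)\C=C\C=C(C)\C=C\[C@H]1C(C)(C)CC(=O)C[C@]1(C)O
F3 | step 16 | (3R,4S)-3-hydroxy-3,5,5-trimethyl-4-[(1E,3E,5E)-3-methyl-6-(trimethylstannyl)hexa-1,3,5-trien-1-yl]cyclohexan-1-one | C[Sn](C)(C)/C=C/C=C(C)/C=C/[C@H]1C(C)(C)CC(=O)C[C@@]1(C)O
F4 | step 5 | (S)-3-oxo-α-ionone | CC(=O)/C=C/[C@H]1C(C)(C)CC(=O)C=C1C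
F5 | step 5 | ethyl (4E)-3-hydroxy-3-methyl-5-[(1S)-2,6,6-trimethyl-4-oxocyclohex-2-en-1-yl]pent-4-enoate (both C3 epimers) | CCOC(=O)CC(C)(O)/C=C/[C@H]1C(C)(C)CC(=O)C=C1C
F6 | step 8 | ethyl (2E,4E)-5-[(1S,2R,3R)-2,3-epoxy-2,6,6-trimethyl-4-oxocyclohexyl]-3-methylpenta-2,4-dienoate | CCOC(=O)/C=C(C)/C=C/[C@H]1C(C)(C)CC(=O)[C@@H]2O[C@]12C
F7 | step 8 | ethyl (2E,4E)-5-[(1S,2S)-2-hydroxy-2,6,6-trimethyl-4-oxocyclohexyl]-3-methylpenta-2,4-dienoate | CCOC(=O)/C=C(C)/C=C/[C@H]1C(C)(C)CC(=O)C[C@]1(C)O
F8 | step 8 | (2E,4E)-5-[(1S,2S,4R)-2,4-dihydroxy-2,6,6-trimethylcyclohexyl]-3-methylpenta-2,4-dien-1-ol | OC/C=C(C)/C=C/[C@H]1C(C)(C)C[C@@H](O)C[C@]1(C)O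
F9 | step 8 | ethyl (2E,4E)-5-[(1S,2S,3S)-2,3-epoxy-2,6,6-trimethyl-4-oxocyclohexyl]-3-methylpenta-2,4-dienoate | CCOC(=O)/C=C(C)/C=C/[C@H]1C(C)(C)CC(=O)[C@H]2O[C@@]12C
F10 | step 8 | ethyl (2E,4E)-5-[(1S,2R)-2-hydroxy-2,6,6-trimethyl-4-oxocyclohexyl]-3-methylpenta-2,4-dienoate | CCOC(=O)/C=C(C)/C=C/[C@H]1C(C)(C)CC(=O)C[C@@]1(C)O
F11 | step 8 | (2E,4E)-5-[(1S,2R,4S)-2,4-dihydroxy-2,6,6-trimethylcyclohexyl]-3-methylpenta-2,4-dien-1-ol | OC/C=C(C)/C=C/[C@H]1C(C)(C)C[C@H](O)C[C@@]1(C)O
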